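The 0.50 M of D charged cannot all stand in solution, being more than the solubility of 0.26 M, so the argument starts from a level of J that stays put while solid lasts.

D 0.50 M; G 1.25 M; E 0.0250 M; time 8.0 h

* amount of J.G at 8.0 h, in percent of the D charged
* concentration of J in solution at 50 min, in percent of saturation
* the change that raises the amount of J.G at 8.0 h, in percent of the D charged most ("none" if none brings more than 2 percentage points) (alder / birch / ash / none)
* amount of J.G at 8.0 h, in percent of the D charged, after ash

- alder: doubling the amount of G, all else as stated
- birch: doubling the solubility in step 1, all else as stated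
- ash: doubling the dissolution coefficient of step 1, all else as stated

- a doubled species enters its step squared and goes two at a time
- solid, in amounts per volume of the solution: D
- at the start none of D is in solution
- J means what is dissolved; the solid is not counted in it
- run time (flask): 8.0 h

    D ⇌ J, rate k1*(cs1 - [J]) while solid is left; crystals form when [J] > cs1 (cs1 = 0.26 M, k1 = 0.011 s⁻¹)
    G ⇌ Z (K2 = 0.62, k2 = 5.1 × 10⁻⁴ s⁻¹)
    D + E → D.E (k3 = 0.23 M⁻¹ s⁻¹)
    2 G → G2 (k4 = 0.0028 M⁻¹ s⁻¹)
    J + G → J.G (k5 = 6.1 × 10⁻⁴ M⁻¹ s⁻¹)

By hand: the gap below saturation halves every 1.05 min, much shorter than the run. With J held at 0.26 M, capture by J is pseudo-first-order in G, while dimerisation goes with the square of G. The concentration at which the two consume G equally, solubility times capture constant over twice the dimerisation constant, is the crossover level G× = 0.0283 M.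

The J.G curve would start at 0.714 M h⁻¹ against the full charge of G. It bends at once, because dimerisation halves G in 2.38 min, far shorter than the run. With step 2 left out, G meets G× at the knee, 1.17 h. Beyond it dimerisation is the smaller loss, and G and Z relax towards each other with a half-life of 0.144 h, shorter than the run. Free G is then 61.7% of G plus Z, so capture halves that pool every 1.97 h, which allows 3.47 halvings before 8.0 h. Integrating both losses with step 2 left out, J.G levels at G× times the natural logarithm of one plus charge over G×: 0.108 M, or 21.6% of D. Solid remains on this reckoning, 0.107 M after saturation, E and J.G are subtracted.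

At 50 min, dimerisation by itself puts G at 0.0568 M on this reckoning, so capture over dissolution opens a gap of 0.315%, putting J at 99.7% of saturation.

| Recipe | G× | J.G, of D |
|---|---|---|
| flask | 0.0283 M | 21.6% |
| alder | 0.0283 M | 25.4% |
| birch, J taken at D less E | 0.0517 M | 33.4% |
| ash | 0.0283 M | 21.6% |

The reckoning therefore picks birch.

The forecast gives 27% (23% to 31%), above the hand figure; 99.3% (98.8% to 99.7%); birch; and 28% (24% to 32%). Its grounds: “the J.G yield is limited by the surviving G and J's concentration”.

The simulation gives 25.5%, 99.6%, birch and 26.5%; the gains are 3.8 percentage points for alder, 9.3 points for birch and 0.99 points for ash.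

In this flask J.G reaches 0.128 M, which is 4.51 times G× and 3.9 points above the hand level, while Z stood at 0.0611 M after 0.800 h. The neighbour with 2.0 M of D has the same solubility, hence the same G× of 0.0283 M and the same reckoned J.G, 5.40% of its D. Carrying this flask's simulated amount over instead gives 6.38%. That neighbour ends with J at 13.0% of its D and J.G at 6.38%.

(The rate constants come from no measurement; the flask was simulated.)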